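## Structural features

The target 14 is a 3,4-dihydroisocoumarin: a benzene ring (ring A, C4a to C8a) fused to a six-membered lactone (ring B: C1, O2, C3, C4). Ring A carries a methyl ether at C6 and a free phenol at C8, which sits peri to the lactone carbonyl and is hydrogen-bonded to it. C3 bears an unbranched chain of eleven carbons (C1' to C11') that ends in a primary alcohol. C3 is the only stereocentre (R). It is a carbinol carbon flanked by two methylene groups (benzylic C4 and C1'), so it has no neighbouring stereocentre to relay from, and its two carbon substituents differ little in size. The fragile elements are the lactone (opened by base, reduced by hydrides), the electron-rich resorcinol-type ring (attacked by strong oxidants and electrophiles) and the two ring oxygens, which must end up differentiated. The real difficulty is to fix C3 and to attach a long chain with a remote oxygen without a series of protecting-group steps. The key step exploits the fact that C3 and C1' to C11' are twelve carbons in a row with an oxygen at each end (O2 and the terminal hydroxyl). That is a cyclododecanone ring opened by inserting one oxygen between the carbonyl carbon (future C11') and its α-carbon (future C3).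

## Logic of the disconnections

**14 to 13.** The O–H at C8 is retraced to an O–CH3 bond. The phenol is carried as a methyl ether because a free phenol next to the acyl group would interfere with the base and oxidant used earlier, and because both ring oxygens are already methylated in 1. No protecting group has to be introduced. The forward step must cleave only the ether peri to the carbonyl and spare the C6 ether, the lactone and the alcohol.

**13 to 12.** The C11' alcohol is retraced to a carboxylic acid. The acid is what opening of a lactone at the chain end delivers, so the chain terminus never needs a protecting group. The forward step must reduce an acid next to an aryl lactone. This is a more reliable distinction than asking a hydride to tell a macrolactone from a benzoate and from the aryl lactone that forms as soon as the C3 oxygen is free.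

**12 to 10.** The O2–C1 bond of ring B is cut, O2 is reconnected to the chain-end carbonyl (C11'), and C1 returns to its methyl ester. This trades the six-membered aryl lactone for a 13-membered lactone that holds C3–O and the chain terminus in one ring. The forward step is a hydrolysis that passes through 11 and must then close only the six-membered lactone. No bond to C3 is touched.

**10 to 8 (key).** The C3–O2 bond is cut and C3 is reconnected to the carbonyl carbon, which contracts the lactone to a 12-membered ketone. The chain, its terminal oxygen and the C3–O bond then all come from one cheap ring, and the carbinol stereocentre becomes a ketone α-stereocentre, for which reliable alkylation chemistry exists. The forward oxidation must insert oxygen on the substituted side, with retention, without prior epimerisation and without attacking ring A.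

**8 to 7 to 5 + 2.** With the ketone written as its chiral hydrazone 7, the C3–C4 bond is cut. It is the only carbon–carbon bond between the arene part and the carbocycle, and it ends at the stereocentre, so forming it can set the configuration. The pieces are a chiral hydrazone and a benzylic bromide. The forward step needs face-selective monoalkylation of the azaenolate 6 and a mild release of the ketone.

**5 to 3 + 4.** The C=N bond is cut to the symmetrical ketone 3 and the auxiliary 4. Because 3 is symmetrical, no regiochemical question arises in the condensation or in the deprotonation.

**2 to 1.** The benzylic C–Br bond is retraced to C–H. The forward step must halogenate the methyl group and not the activated ring.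

## Other disconnections considered

**Alternative 1:** The cut is the C4a–C8a bond of ring A. In the forward direction, a mild base would make the diketo-dioxinone A1 attack its C4a ketone through C8a; dehydration and enolisation of the C6 ketone then give the benzodioxinone A2. A2 would be methylated at its free phenol. Release of the C3 alkoxide would then open the dioxinone carbonyl, closing ring B and freeing the C8 phenol in one event, and the benzyl ether would be removed last.
- In favour: the two ring oxygens emerge already differentiated, so no selective ether cleavage is needed. On this point the alternative is better than the chosen plan.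
- Also in favour: the aromatisation is driven thermodynamically and is regiochemically unambiguous, which makes it at least the equal of the peracid step in mechanistic certainty.
- Against: A1 is a sensitive polycarbonyl compound whose C3 silyloxy group is β to the C4a ketone, so base can eliminate it.
- Against: A1 needs a separately made chiral β-oxygenated acyl unit with a long ω-benzyloxy chain, and three kinds of protecting group.
- Comparison: this route spends its effort on building ring A, which the chosen plan buys in 1. It is expected to be several steps longer than the eight steps from 1 and 3.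

**Alternative 2:** The cuts are C3–C4 and C1–O2. A chiral bifunctional squaramide–amine catalyst would make the enol of anhydride A3 add through C4 to aldehyde A4, and the new alkoxide would acylate at C1 to give acid A5. Decarboxylation at C4, debenzylation and the C8 ether cleavage would follow.
- In favour: it is the most convergent plan. Ring B and C3 arise in one catalytic step from two achiral pieces, with no stoichiometric auxiliary. On this point it is better than the chosen plan.
- Against: the two methoxy groups make A3 harder to enolise, and A4 is an unhindered, enolisable aliphatic aldehyde. This class is less secure for such annulations than aromatic aldehydes.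
- Against: the C4 carboxyl is not truly traceless. Its removal needs a separate thermal or radical step, and an anion at C4 can expel the C3–O bond and open ring B.
- Comparison: the step count would be about equal to the chosen plan if the decarboxylation is clean, and the final ether cleavage is the same. The C3 configuration would rest on a catalyst–substrate match. In the chosen plan it is transferred by a stereospecific rearrangement.

**Alternative 3:** The cut is C8a–C1. A silyl triflate would ionise the acetal carbon of the methoxymethyl ether A6, and the cationic carbon would be captured by the ring position ortho to the side chain to give isochroman A7. C1 would then be oxidised to the lactone, the silyl ether removed and the C8 ether cleaved.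
- In favour: the stereocentre of A6 can come from a terminal epoxide of secure optical purity opened by an aryl nucleophile. This is more certain than an azaenolate alkylation in a twelve-membered ring, and here the alternative is better.
- Also in favour: the ring closure uses the electron-rich arene as the nucleophile and has no regiochemical ambiguity, because both ortho positions are equivalent. The chosen plan has to protect the same ring from a peracid.
- Against: A7 is at the ether oxidation level. The benzylic oxidation at C1 must be done next to a second benzylic position (C4) and on an oxidisable ring.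
- Against: the chain, the epoxide, the acetal and the silyl ether add steps, and the C8 ether cleavage is still required.
- Comparison: the route has a redox detour and a longer linear sequence. The chosen plan never changes the oxidation level of C1.

Key step: step 5

Remark on the chemistry: the sense of induction of the hydrazone alkylation is assumed to follow the usual chelated azaenolate model in the twelve-membered ring as well (ring-cis azaenolate). On that model the R auxiliary 4, not its enantiomer, leads to the R ketone, because the entering arylmethyl group outranks the ring methylene. The descriptors were re-derived as R in 8, R in 10 and R in 14.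

## Route

**Step 1**
Reactants: 1 methyl 2,4-dimethoxy-6-methylbenzoate
Product: 2 methyl 2-(bromomethyl)-4,6-dimethoxybenzoate
Conditions: NBS (1.05 equiv), 2,2'-azobis(2-methylpropanenitrile) (5 mol%), PhCF3, 85 °C, hν
Reagents that add atoms: N-bromosuccinimide, O=C1CCC(=O)N1Br
Why: Wohl–Ziegler bromination; bromine atoms abstract benzylic hydrogen and the benzylic radical is trapped by the low stationary concentration of Br2. The ester lowers the nucleophilicity of the ring and the non-polar medium disfavours ionic ring bromination.

**Step 2**
Reactants: 3 cyclododecanone; 4 (R)-1-amino-2-(methoxymethyl)pyrrolidine (RAMP)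
Product: 5 (2R)-N-cyclododecylidene-2-(methoxymethyl)pyrrolidin-1-amine
Conditions: toluene, 4-MeC6H4SO3H·H2O (1 mol%), Dean–Stark, reflux
Reagents that add atoms: none
Why: Acid-catalysed hydrazone condensation driven by azeotropic removal of water. The ketone is symmetrical, so only one hydrazone can form, and the stereocentre of the auxiliary is not involved.

**Step 3**
Reactants: 5 (2R)-N-cyclododecylidene-2-(methoxymethyl)pyrrolidin-1-amine; 2 methyl 2-(bromomethyl)-4,6-dimethoxybenzoate
Product: 7 methyl 2,4-dimethoxy-6-{[(1R)-2-{[(2R)-2-(methoxymethyl)pyrrolidin-1-yl]imino}cyclododecyl]methyl}benzoate, via lithium azaenolate 6 (not isolated)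
Conditions: LiN(i-Pr)2 (1.1 equiv), THF, 0 °C; then 2, −100 °C → rt
Reagents that add atoms: none
Why: RAMP-hydrazone alkylation (the SAMP/RAMP method): deprotonation gives the lithium azaenolate 6, in which the methoxymethyl arm chelates lithium and blocks one face, and the benzylic bromide enters by SN2 from the open face. With the R auxiliary this face gives the R configuration at the new centre, the mirror image of the S outcome known for the S auxiliary when the entering group has priority over the resident one.

**Step 4**
Reactants: 7 methyl 2,4-dimethoxy-6-{[(1R)-2-{[(2R)-2-(methoxymethyl)pyrrolidin-1-yl]imino}cyclododecyl]methyl}benzoate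
Product: 8 methyl 2,4-dimethoxy-6-{[(1R)-2-oxocyclododecyl]methyl}benzoate
Conditions: sat. aq. (CO2H)2, Et2O, rt, two-phase
Reagents that add atoms: water, O
Why: Hydrolytic cleavage of the hydrazone with a weak acid; the auxiliary passes into the aqueous layer as its oxalate and can be recovered. The conditions are too mild to enolise the α-branched ketone, and ozone is avoided because of the electron-rich ring.

**Step 5**
Reactants: 8 methyl 2,4-dimethoxy-6-{[(1R)-2-oxocyclododecyl]methyl}benzoate
Product: 10 methyl 2,4-dimethoxy-6-{[(2R)-13-oxooxacyclotridecan-2-yl]methyl}benzoate, via Criegee adduct 9 (not isolated)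
Conditions: mCPBA (2.5 equiv), Na2HPO4 (5 equiv), CH2Cl2, 0 °C → rt, dark
Reagents that add atoms: 3-chloroperoxybenzoic acid (mCPBA), OOC(=O)c1cccc(Cl)c1
Why: The peracid adds to the ketone carbonyl to give the peroxy-hemiketal 9, and the ring carbon antiperiplanar to the O–O bond shifts to oxygen as 3-chlorobenzoate leaves. This is a Baeyer–Villiger oxidation, and the closest known reaction type is the conversion of 2-alkylcycloalkanones, large rings included, into lactones substituted at the carbinol carbon. The 13-membered ring is not closed end to end; it arises by a 1,2-shift that enlarges the 12-membered carbocycle by one atom, so no dilution is needed. The carbinol stereocentre at C3 is controlled by the substrate alone: the shift is concerted and suprafacial, so the migrating carbon keeps its configuration and R in 8 becomes R in 10. The step needs regioselectivity, which the substrate secures because the branched secondary α-carbon carries positive charge better than the ring methylene and migrates first. It also needs chemoselectivity: the ester deactivates ring A towards the peracid, and the solid phosphate buffer removes the acid that would catalyse ring hydroxylation or enolisation of 8. Ketone 8 should be oxidised soon after it is made so that its α-centre has no time to equilibrate.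

**Step 6**
Reactants: 10 methyl 2,4-dimethoxy-6-{[(2R)-13-oxooxacyclotridecan-2-yl]methyl}benzoate
Product: 12 11-[(3R)-6,8-dimethoxy-1-oxo-3,4-dihydro-1H-isochromen-3-yl]undecanoic acid, via dilithium dicarboxylate 11 (not isolated)
Conditions: LiOH·H2O (6 equiv), THF–H2O, 50 °C; then 2 M HCl to pH 1, 40 °C
Reagents that add atoms: lithium hydroxide, [Li+].[OH-]
Why: Saponification opens the macrolactone by acyl–oxygen cleavage; the freed C3 alkoxide transacylates the neighbouring hindered benzoate and hydroxide opens the resulting aryl lactone, so the material collects as 11. On acidification only the δ-hydroxy acid can close to a six-membered ring (acid-catalysed lactonisation), the remote carboxyl stays free, and no bond to C3 is broken.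

**Step 7**
Reactants: 12 11-[(3R)-6,8-dimethoxy-1-oxo-3,4-dihydro-1H-isochromen-3-yl]undecanoic acid
Product: 13 (3R)-3-(11-hydroxyundecyl)-6,8-dimethoxy-3,4-dihydro-1H-isochromen-1-one
Conditions: BH3·THF (1.5 equiv), THF, 0 °C → rt; then H2O
Reagents that add atoms: none
Why: Chemoselective borane reduction: the carboxylic acid is reduced quickly through its acyloxyborane. The aryl lactone, conjugated to a donor-substituted ring, is a much poorer substrate for the electrophilic hydride donor and should remain.

**Step 8**
Reactants: 13 (3R)-3-(11-hydroxyundecyl)-6,8-dimethoxy-3,4-dihydro-1H-isochromen-1-one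
Product: 14 (3R)-8-hydroxy-3-(11-hydroxyundecyl)-6-methoxy-3,4-dihydro-1H-isochromen-1-one
Conditions: BCl3 (3 equiv), CH2Cl2, −78 → 0 °C; then H2O
Reagents that add atoms: none
Why: Chelation-directed Lewis-acid ether cleavage: boron binds the lactone carbonyl and the peri C8 methoxy oxygen in a six-membered chelate, chloride removes that methyl group by SN2, and water frees the phenol. The C6 ether cannot chelate and should stay, and the primary alcohol is only borylated reversibly.

## Compound list

1 | methyl 2,4-dimethoxy-6-methylbenzoate | COC(=O)c1c(C)cc(OC)cc1OC | starting material
2 | methyl 2-(bromomethyl)-4,6-dimethoxybenzoate | COC(=O)c1c(CBr)cc(OC)cc1OC | intermediate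
3 | cyclododecanone | O=C1CCCCCCCCCCC1 | starting material
4 | (R)-1-amino-2-(methoxymethyl)pyrrolidine (RAMP) | COC[C@H]1CCCN1N | starting material
5 | (2R)-N-cyclododecylidene-2-(methoxymethyl)pyrrolidin-1-amine | COC[C@H]1CCCN1N=C1CCCCCCCCCCC1 | intermediate
6 | lithium (cyclododec-1-en-1-yl)[(2R)-2-(methoxymethyl)pyrrolidin-1-yl]azanide, ring-cis azaenolate | [Li]N(N1CCC[C@@H]1COC)/C1=C/CCCCCCCCCC1 | intermediate
7 | methyl 2,4-dimethoxy-6-{[(1R)-2-{[(2R)-2-(methoxymethyl)pyrrolidin-1-yl]imino}cyclododecyl]methyl}benzoate | COC(=O)c1c(OC)cc(OC)cc1C[C@H]1CCCCCCCCCCC1=NN1CCC[C@@H]1COC | intermediate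
8 | methyl 2,4-dimethoxy-6-{[(1R)-2-oxocyclododecyl]methyl}benzoate | COC(=O)c1c(OC)cc(OC)cc1C[C@H]1CCCCCCCCCCC1=O | intermediate
9 | methyl 2-{[(1R)-2-[(3-chlorobenzoyl)peroxy]-2-hydroxycyclododecyl]methyl}-4,6-dimethoxybenzoate (Criegee adduct, hemiketal carbon undefined) | COC(=O)c1c(OC)cc(OC)cc1C[C@H]1CCCCCCCCCCC1(O)OOC(=O)c1cccc(Cl)c1 | intermediate
10 | methyl 2,4-dimethoxy-6-{[(2R)-13-oxooxacyclotridecan-2-yl]methyl}benzoate | COC(=O)c1c(OC)cc(OC)cc1C[C@H]1CCCCCCCCCCC(=O)O1 | intermediate
11 | dilithium (12R)-13-(2-carboxylato-3,5-dimethoxyphenyl)-12-hydroxytridecanoate | [Li+].[Li+].COc1cc(OC)c(C([O-])=O)c(C[C@H](O)CCCCCCCCCCC([O-])=O)c1 | intermediate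
12 | 11-[(3R)-6,8-dimethoxy-1-oxo-3,4-dihydro-1H-isochromen-3-yl]undecanoic acid | COc1cc(OC)c2c(c1)C[C@@H](CCCCCCCCCCC(=O)O)OC2=O | intermediate
13 | (3R)-3-(11-hydroxyundecyl)-6,8-dimethoxy-3,4-dihydro-1H-isochromen-1-one | COc1cc(OC)c2c(c1)C[C@@H](CCCCCCCCCCCO)OC2=O | intermediate
14 | (3R)-8-hydroxy-3-(11-hydroxyundecyl)-6-methoxy-3,4-dihydro-1H-isochromen-1-one | COc1cc(O)c2c(c1)C[C@@H](CCCCCCCCCCCO)OC2=O | target

## Step count and least certain steps

Total: 8 steps. Longest linear sequence: 7 steps (steps 2 to 8, from 3 and 4). The arm from 1 is one step long and joins at step 3.

**Step 5 (key step).** Addition of the peracid to the hindered, transannularly crowded twelve-membered ketone may be slow. During a long reaction, hydroxylation of the activated ring positions, migration of the methylene carbon, or enolisation at the α-centre could compete. The fallback sets out from 8 and comes back at 10. Both open ring positions would be brominated with N-bromosuccinimide in MeCN at 0 °C in the dark to give methyl 3,5-dibromo-2,4-dimethoxy-6-{[(1R)-2-oxocyclododecyl]methyl}benzoate F1. The blocked, electron-poorer ring should then tolerate the stronger buffered CF3CO3H (from (CF3CO)2O and H2O2·urea, Na2HPO4, CH2Cl2, 0 °C), which should give methyl 3,5-dibromo-2,4-dimethoxy-6-{[(2R)-13-oxooxacyclotridecan-2-yl]methyl}benzoate F2. Hydrogenolysis of both carbon–bromine bonds (H2, palladium on carbon, NaOAc, MeOH–EtOAc) would return to 10.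

**Step 3.** The azaenolate geometry is not locked in the flexible large ring, so facial selectivity may be poor, and deprotonation may be slow. Because the auxiliary is still attached in 7, a minor diastereomer can in principle be removed by ordinary chromatography before step 4. The fallback gives up auxiliary control; it sets out from 3 and 2 and comes back at 10. The lithium enolate of 3 (LiN(i-Pr)2, THF, −78 °C) would be alkylated with 2 to give racemic methyl 2,4-dimethoxy-6-[(2-oxocyclododecyl)methyl]benzoate F3. This would be oxidised as in step 5 to racemic methyl 2,4-dimethoxy-6-[(13-oxooxacyclotridecan-2-yl)methyl]benzoate F4, whose carbinol centre can no longer epimerise. The enantiomers would be separated by preparative chromatography on a chiral stationary phase. The R enantiomer is 10, and methyl 2,4-dimethoxy-6-{[(2S)-13-oxooxacyclotridecan-2-yl]methyl}benzoate F5 is set aside.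

**Step 1.** Ionic bromination of the activated ring may compete with benzylic hydrogen abstraction, and a second bromination at the benzylic carbon is possible. The fallback replaces the radical process by a carbanion; it sets out from 1 and comes back at 7. Lateral deprotonation of 1 with LiN(i-Pr)2 (THF, −78 °C) and inverse addition of the benzylic anion to C2Cl6 should give methyl 2-(chloromethyl)-4,6-dimethoxybenzoate F6. This takes the place of 2 in step 3, at a somewhat higher alkylation temperature.

**Step 4.** Hydrolysis of the hindered C=N bond may be slow, and forcing acid would invite loss of configuration through enolisation. The fallback activates the hydrazone by quaternisation; it sets out from 7 and comes back at 8. Methylation of the pyrrolidine nitrogen with MeI should give methyl 2,4-dimethoxy-6-{[(1R)-2-{[(2R)-2-(methoxymethyl)-1-methylpyrrolidin-1-ium-1-yl]imino}cyclododecyl]methyl}benzoate iodide F7. This hydrazonium salt is hydrolysed far more readily, in a two-phase system of pentane and dilute HCl with short contact time.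

**Step 8.** The free primary alcohol consumes Lewis acid, and if the mixture has to be warmed, the C6 ether may also be cleaved or the borylated alcohol may be substituted by chloride. The fallback masks the alcohol; it sets out from 13 and comes back at 14. Acetylation (Ac2O, pyridine) should give 11-[(3R)-6,8-dimethoxy-1-oxo-3,4-dihydro-1H-isochromen-3-yl]undecyl acetate F8. BCl3 at −78 °C should then give 11-[(3R)-8-hydroxy-6-methoxy-1-oxo-3,4-dihydro-1H-isochromen-3-yl]undecyl acetate F9. Hydrolysis with LiOH in THF–H2O followed by acidification, which re-closes any opened ring B as in step 6, would give 14.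

## Further compounds

F1 | step 5 | methyl 3,5-dibromo-2,4-dimethoxy-6-{[(1R)-2-oxocyclododecyl]methyl}benzoate | COC(=O)c1c(OC)c(Br)c(OC)c(Br)c1C[C@H]1CCCCCCCCCCC1=O
F2 | step 5 | methyl 3,5-dibromo-2,4-dimethoxy-6-{[(2R)-13-oxooxacyclotridecan-2-yl]methyl}benzoate | COC(=O)c1c(OC)c(Br)c(OC)c(Br)c1C[C@H]1CCCCCCCCCCC(=O)O1
F3 | step 3 | racemic methyl 2,4-dimethoxy-6-[(2-oxocyclododecyl)methyl]benzoate | COC(=O)c1c(OC)cc(OC)cc1CC1CCCCCCCCCCC1=O
F4 | step 3 | racemic methyl 2,4-dimethoxy-6-[(13-oxooxacyclotridecan-2-yl)methyl]benzoate | COC(=O)c1c(OC)cc(OC)cc1CC1CCCCCCCCCCC(=O)O1
F5 | step 3 | methyl 2,4-dimethoxy-6-{[(2S)-13-oxooxacyclotridecan-2-yl]methyl}benzoate | COC(=O)c1c(OC)cc(OC)cc1C[C@@H]1CCCCCCCCCCC(=O)O1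
F6 | step 1 | methyl 2-(chloromethyl)-4,6-dimethoxybenzoate | COC(=O)c1c(CCl)cc(OC)cc1OC
F7 | step 4 | methyl 2,4-dimethoxy-6-{[(1R)-2-{[(2R)-2-(methoxymethyl)-1-methylpyrrolidin-1-ium-1-yl]imino}cyclododecyl]methyl}benzoate iodide | COC(=O)c1c(OC)cc(OC)cc1C[C@H]1CCCCCCCCCCC1=N[N+]1(C)CCC[C@@H]1COC.[I-]
F8 | step 8 | 11-[(3R)-6,8-dimethoxy-1-oxo-3,4-dihydro-1H-isochromen-3-yl]undecyl acetate | COc1cc(OC)c2c(c1)C[C@@H](CCCCCCCCCCCOC(C)=O)OC2=O
F9 | step 8 | 11-[(3R)-8-hydroxy-6-methoxy-1-oxo-3,4-dihydro-1H-isochromen-3-yl]undecyl acetate | COc1cc(O)c2c(c1)C[C@@H](CCCCCCCCCCCOC(C)=O)OC2=O
A1 | alternative 1 | 6-[(6R)-17-(benzyloxy)-6-(tert-butyldimethylsilyloxy)-2,4-dioxoheptadecyl]-2,2-dimethyl-4H-1,3-dioxin-4-one | CC1(C)OC(=O)C=C(CC(=O)CC(=O)C[C@@H](CCCCCCCCCCCOCc2ccccc2)O[Si](C)(C)C(C)(C)C)O1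
A2 | alternative 1 | 5-[(2R)-13-(benzyloxy)-2-(tert-butyldimethylsilyloxy)tridecyl]-7-hydroxy-2,2-dimethyl-4H-1,3-benzodioxin-4-one | CC1(C)OC(=O)c2c(O1)cc(O)cc2C[C@@H](CCCCCCCCCCCOCc3ccccc3)O[Si](C)(C)C(C)(C)C
A3 | alternative 2 | 6,8-dimethoxy-1H-isochromene-1,3(4H)-dione (6,8-dimethoxyhomophthalic anhydride) | COc1cc(OC)c2c(c1)CC(=O)OC2=O
A4 | alternative 2 | 12-(benzyloxy)dodecanal | O=CCCCCCCCCCCCOCc1ccccc1
A5 | alternative 2 | (3R,4S)-3-[11-(benzyloxy)undecyl]-6,8-dimethoxy-1-oxoisochromane-4-carboxylic acid | COc1cc(OC)c2c(c1)[C@H](C(=O)O)[C@@H](CCCCCCCCCCCOCc3ccccc3)OC2=O
A6 | alternative 3 | 1,3-dimethoxy-5-[(2R)-2-(methoxymethoxy)-13-(triisopropylsilyloxy)tridecyl]benzene | COc1cc(OC)cc(c1)C[C@@H](CCCCCCCCCCCO[Si](C(C)C)(C(C)C)C(C)C)OCOC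
A7 | alternative 3 | (3R)-6,8-dimethoxy-3-[11-(triisopropylsilyloxy)undecyl]isochromane | COc1cc(OC)c2c(c1)C[C@@H](CCCCCCCCCCCO[Si](C(C)C)(C(C)C)C(C)C)OC2
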